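## The problem

Compound 14 is a 2,3-dihydrobenzofuran in which ring A is fused through C3a and C7a to the ring O1–C2–C3–C3a–C7a. C2 carries a 4-hydroxyphenyl group (ring B), C3 a carboxamide and C5, para to O1, an (E)-acrylamide; both amide nitrogens end in the same 4-guanidinobutyl chain, so the molecule is formally a dehydrodimer of 4-coumaroylagmatine. The two adjacent stereocentres are (2R) and (3R), with aryl and carboxamide trans. C3 is benzylic and α to a carbonyl group, so it epimerises with base and settles in the more stable trans arrangement, whereas C2, a benzylic ether carbon, can invert only if a ring bond breaks; C2 can therefore control C3 and is the only centre that must be set in absolute terms. The fragile groups are the two strongly basic guanidines (to be carried protected and freed last), the cinnamoyl double bond (no reducing or strongly nucleophilic reagents) and the 4-hydroxybenzylic aryl ether C2–O1, which a free 4-phenoxide can open to a quinone methide, so hot alkali after the phenol is unmasked is excluded. The enabling feature is that O1, C2, C3, C3a and C7a, together with the exocyclic carboxyl carbon on C3, are the six ring atoms of a chroman-4-one whose carbonyl carbon has been pushed out of the ring. A 2-arylchroman-4-one with C2 in place maps onto the target by one 1,2-shift of the ring A carbon from the carbonyl carbon to the neighbouring methylene, and ring A then needs only a handle para to O1 for the side chain.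

## Retrosynthesis

**14 ⇒ 13.** The four N–CO2tBu bonds of the guanidines are cut last. Free guanidines would make every earlier intermediate a polar salt and would compete in acylations; as Boc derivatives they are neutral and fall under acid, which spares the amides, the alkene and the trans ring. The forward step asks only for acidolysis.

**13 ⇒ 11 + two molecules of 12.** The two amide C–N bonds are cut together. Both side chains end in the same amine, so diacid 11 can be acylated twice by 12 in one operation, without differentiating the C3 carboxyl from the cinnamic carboxyl. Forming the cinnamamide first and the C3 amide second would cost one step more. The forward reaction must acylate an amine beside a free phenol and must not open the ring.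

**11 ⇒ 10.** The O–CH3 bond of the C3 ester and the O–acyl bond of the phenol ester are cut in one hydrolysis. A pivalate is chosen for the phenol for three reasons: it makes ring B a poor migrating group in the key step, it resists acid-catalysed methanolysis there (an acetate might not), and it leaves with cold hydroxide together with the methyl ester. An aryl sulfonate would be as deactivating but would call for hot hydroxide, under which the freed 4-phenoxide can open the C2–O1 bond.

**10 ⇒ 8 + 9.** The C5–Cβ bond of the cinnamic acid is cut to aryl bromide 8 and acrylic acid 9 (Heck reaction). The bromine sits para to O1 from the very first compound, so no late functionalisation of ring A with its regiochemical uncertainty is needed. Acrylic acid delivers the side chain at the right oxidation level and with (E) geometry.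

**8 ⇒ 4 (key disconnection).** The C3–C3a bond is cut and the ring A carbon is returned to the carboxyl carbon, which re-expands the dihydrofuran ester to flavanone 4. The precursor has one stereocentre instead of two and its six-membered ring is available by conjugate addition. In the forward direction an aryl-λ3-iodane in acidic orthoformate must move ring A, not ring B, to C3 and must place the ester trans to the C2 aryl group. The transient enol ether 5, iodanyl ketal 6 and orthoester 7 lie on that path.

**4 ⇒ 3 ⇒ 1 + 2.** The pivalate O–acyl bond is cut first, then the C2–aryl bond. This leads to 6-bromochromone 1 and 4-hydroxyphenylboronic acid 2, joined by an enantioselective conjugate addition under a chiral pyridine–oxazoline complex of divalent palladium. This is the only step in which absolute configuration is created. An oxa-Michael closure of a 2'-hydroxychalcone would make the same ring but has no comparably general asymmetric version for an unactivated chalcone.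

## Roads not taken

**Alternative 1:** Ring A would be built last by cyclotrimerisation of the 1,6-diyne tert-butyl{[(2S,3R)-3-(4-tert-butoxyphenyl)-2-ethynyl-3-(ethynyloxy)propyl]oxy}dimethylsilane A2 with acetylene A3 on RhCl(PPh3)3. This forms C3a–C7a, C4–C5 and C6–C7 and closes ring A and the dihydrofuran ring together, giving (2R,3S)-2-(4-tert-butoxyphenyl)-3-[(tert-butyldimethylsilyloxy)methyl]-2,3-dihydrobenzofuran A1.

- Merits: both stereocentres would be set in an open chain before any ring exists; C3 carries a CH2O group and cannot epimerise on the way; and the tert-butyl ether would fall in the final acid step, so no hydroxide would ever meet the free phenol. In these respects it is safer than the chosen plan.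
- Weak points: A2 is a secondary alkyl ethynyl ether with a β-hydrogen, a class that is laborious to make and prone to thermal loss of ketene. A1 arrives with an unsubstituted ring A, so C5 would have to be halogenated in competition with the electron-rich ring B. The CH2O group must then be raised two oxidation levels to the acid.
- Comparison: this would roughly double the step count. The chosen plan sets against it a C5 bromide present from compound 1, a C3 carbon born as an ester, and seven steps in all.

**Alternative 2:** The O1–C7a bond would be closed by fluoride displacement. The alkoxide of 3-[(1R,2S)-1-(4-tert-butoxyphenyl)-1-hydroxybut-3-en-2-yl]-4-fluorobenzonitrile A5 (Cs2CO3, DMF) attacks the fluorine-bearing carbon para to the nitrile and gives (2R,3S)-2-(4-tert-butoxyphenyl)-3-vinyl-2,3-dihydrobenzofuran-5-carbonitrile A4, the cis isomer.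

- Merits: the ring closure is more predictable than an oxidative rearrangement, has no competing migration and does not touch C2; the phenol is again freed by acid at the end.
- Weak points: A5 needs two adjacent stereocentres made by separate asymmetric chemistry, and its doubly activated C–H (allylic and benzylic to a cyanoarene) invites alkene migration under the basic closure. After the key step the vinyl group must be cleaved oxidatively to the acid, the nitrile reduced and homologated to the acrylate, and C3 epimerised from cis to trans.
- Comparison: the two masked groups cost about five redox and homologation steps that the chosen plan does not need, since both carboxyl carbons of 14 enter at the right oxidation level and the trans relation comes out of the key step itself.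

**Alternative 3:** A chiral phosphoric acid such as 3,3'-bis(2,4,6-triisopropylphenyl)-1,1'-binaphthalene-2,2'-diyl hydrogen phosphate would dehydrate tert-butyl 2-(5-bromo-2-hydroxyphenyl)-3-hydroxy-3-(4-hydroxyphenyl)propanoate A7 (all four stereoisomers) to a para-quinone methide. The ortho phenol would add to its exocyclic carbon, forming O1–C2, to give tert-butyl (2R,3R)-5-bromo-2-(4-hydroxyphenyl)-2,3-dihydrobenzofuran-3-carboxylate A6.

- Merits: this is the shortest road on paper. A7 needs no stereocontrol, the phenol is never protected, and the tert-butyl ester is cleaved by acid, so the hydroxide step that is the weak point of the chosen endgame disappears. In step economy and endgame mildness it is better.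
- Weak points: the catalyst must override a fast uncatalysed intramolecular addition. The quinone methide erases only C2, so funnelling four isomers into one also needs C3 to epimerise under weak acid, or the result is at best a resolution. The product can re-ionise at C2 under the same acid, which leaves the absolute configuration resting on the centre that the catalyst does not set.
- Comparison: the chosen plan sets against this an enantioselective step of an established type for C2 and a stereospecific migration for C3.

Key step: step 3

Assumptions:
- (S)-t-BuPyOx is expected, by analogy with its sense of induction on 3-substituted cyclohexenones, to give the (2R) flavanone; should the opposite sense be found, the (R)-ligand is used.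
- N,N'-di-Boc-agmatine 12 is taken as a catalogue compound.
- Compound 14 would be isolated as its bis(trifluoroacetate) and is listed as the free base.

## Route

**Step 1**
Reactants: 1 6-bromochromone (6-bromo-4H-chromen-4-one); 2 (4-hydroxyphenyl)boronic acid
Product: 3 (2R)-6-bromo-2-(4-hydroxyphenyl)chroman-4-one
Conditions: Pd(OCOCF3)2 (5 mol %), (S)-t-BuPyOx [(S)-4-tert-butyl-2-(pyridin-2-yl)-4,5-dihydrooxazole, 6 mol %], NH4PF6 (30 mol %), H2O (5 equiv), ClCH2CH2Cl, 60 °C
Reagents that add atoms: none
Why: Asymmetric conjugate addition of an arylboronic acid to a chromone under cationic divalent palladium: the aryl group is transferred from boron to palladium, the C2=C3 bond inserts on the face left open by the tert-butyl group of the ligand, and water protonates the palladium enolate, setting C2 as (R). The aryl bromide is inert because no zerovalent palladium is formed, and the wet, weakly acidic medium should tolerate the phenol and does not open the flavanone.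

**Step 2**
Reactants: 3 (2R)-6-bromo-2-(4-hydroxyphenyl)chroman-4-one
Product: 4 4-[(2R)-6-bromo-4-oxochroman-2-yl]phenyl pivalate
Conditions: t-BuCOCl (1.2 equiv), pyridine (3 equiv), CH2Cl2, 0 °C → rt
Reagents that add atoms: pivaloyl chloride, CC(C)(C)C(Cl)=O
Why: O-Acylation of the phenol by the acid chloride with pyridine as acid scavenger; pyridine is too weak a base to enolise the ketone or to ionise the phenol, so the reversible ring opening to the chalcone that racemises flavanones is not triggered.

**Step 3**
Reactants: 4 4-[(2R)-6-bromo-4-oxochroman-2-yl]phenyl pivalate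
Product: 8 methyl (2R,3R)-5-bromo-2-[4-(pivaloyloxy)phenyl]-2,3-dihydrobenzofuran-3-carboxylate, via methyl enol ether 5 (not isolated), via trans-3-iodanyl dimethyl ketal 6 (not isolated), via trimethyl orthoester 7 (not isolated)
Conditions: PhI(OAc)2 (1.2 equiv), conc. H2SO4 (0.5 equiv), HC(OMe)3, 0 °C → rt; aq. NaHCO3
Reagents that add atoms: trimethyl orthoformate, COC(OC)OC; water, O
Why: Oxidative ring contraction of a flavanone by a 1,2-aryl shift, a reaction type known for flavanones with PhI(OAc)2/H2SO4 or Tl(NO3)3 in trimethyl orthoformate and akin to the hypervalent-iodine rearrangement of aryl ketones to arylacetic esters. Acid and the orthoformate turn ketone 4 into enol ether 5, whose C3 attacks the trivalent iodine of PhI(OAc)2 on the face anti to the C2 aryl group; methanol caps C4 and gives ketal 6 with the aryl and iodanyl groups trans-diequatorial. In that half-chair the C4–C4a bond is antiperiplanar to the C3–I bond, so the ring A carbon C4a, pushed by the two methoxy oxygens on C4, shifts to C3 with inversion while iodobenzene leaves; the dimethoxycarbenium ion is trapped as orthoester 7 and ends as the methyl ester on work-up. The dihydrofuran ring thus arises by contraction and not by cyclisation of a chain: C4a bridges C4 and C3 in a phenonium-like three-membered transition state (3-exo-tet attack on C3) and the new C3–C3a bond replaces C4–C4a. The new stereocentre C3 is set by C2 under substrate control, anti iodination followed by invertive migration placing the ester trans to the aryl group, and the thermodynamic preference for trans backs this up; C2 and the C2–O1 bond are untouched, so the (2R) centre is carried over. The step needs ring A to migrate in preference to the 2→3 shift of ring B (isoflavone) and to dehydrogenation (flavone): the pivaloyloxy group makes ring B a poor migrating group, ring B is gauche and not anti to the leaving group in the diequatorial conformer, and C4a is ortho to the donor O1.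

**Step 4**
Reactants: 8 methyl (2R,3R)-5-bromo-2-[4-(pivaloyloxy)phenyl]-2,3-dihydrobenzofuran-3-carboxylate; 9 acrylic acid
Product: 10 (E)-3-[(2R,3R)-3-(methoxycarbonyl)-2-[4-(pivaloyloxy)phenyl]-2,3-dihydrobenzofuran-5-yl]acrylic acid
Conditions: Pd(OAc)2 (5 mol %), P(o-tol)3 (10 mol %), Et3N (4 equiv), DMF, 90 °C; then 1 M HCl
Reagents that add atoms: none
Why: Heck reaction: zerovalent palladium inserts into the C5–Br bond, syn insertion of the acrylate and syn β-hydride elimination give the (E)-cinnamic acid, and the aryl pivalate C–O bond is inert to palladium. Et3N can move C3 only towards the more stable trans ester, so any cis isomer from step 3 converges here, and it cannot touch C2.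

**Step 5**
Reactants: 10 (E)-3-[(2R,3R)-3-(methoxycarbonyl)-2-[4-(pivaloyloxy)phenyl]-2,3-dihydrobenzofuran-5-yl]acrylic acid
Product: 11 (2R,3R)-5-[(E)-2-carboxyvinyl]-2-(4-hydroxyphenyl)-2,3-dihydrobenzofuran-3-carboxylic acid
Conditions: LiOH·H2O (6 equiv), THF/H2O 3:1, 0 °C → rt; then 1 M HCl to pH 3
Reagents that add atoms: lithium hydroxide, [Li+].[OH-]
Why: Saponification of the methyl ester and of the aryl pivalate in one operation; once C3 carries a carboxylate its hydrogen is no longer acidic, and low temperature with prompt acidification keeps the freed 4-phenoxide from opening the C2–O1 bond. Any epimerisation at C3 before hydrolysis leads back to trans.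

**Step 6**
Reactants: 11 (2R,3R)-5-[(E)-2-carboxyvinyl]-2-(4-hydroxyphenyl)-2,3-dihydrobenzofuran-3-carboxylic acid; 12 N,N'-di-Boc-agmatine [N-(4-aminobutyl)-N',N''-bis(tert-butoxycarbonyl)guanidine] (2.4 equiv)
Product: 13 (2R,3R)-N-{4-[N',N''-bis(tert-butoxycarbonyl)guanidino]butyl}-5-[(E)-3-({4-[N',N''-bis(tert-butoxycarbonyl)guanidino]butyl}amino)-3-oxoprop-1-en-1-yl]-2-(4-hydroxyphenyl)-2,3-dihydrobenzofuran-3-carboxamide
Conditions: EDC·HCl (2.6 equiv), HOBt (2.6 equiv), i-Pr2NEt (3 equiv), DMF, 0 °C → rt
Reagents that add atoms: none
Why: Carbodiimide-mediated amide coupling with HOBt as acyl-transfer additive; both carboxyl groups take the same primary amine, so no differentiation is needed. The phenol is a far poorer nucleophile than the amine, any aryl ester formed would be aminolysed by the excess of 12, and i-Pr2NEt in DMF does not ionise the phenol.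

**Step 7**
Reactants: 13 the tetra-Boc bis-amide
Product: 14 (2R,3R)-N-(4-guanidinobutyl)-5-[(E)-3-[(4-guanidinobutyl)amino]-3-oxoprop-1-en-1-yl]-2-(4-hydroxyphenyl)-2,3-dihydrobenzofuran-3-carboxamide
Conditions: CF3CO2H/CH2Cl2 1:1, 0 °C → rt
Reagents that add atoms: none
Why: Acidolysis of the four tert-butyl carbamates (Boc removal) frees both guanidines as their trifluoroacetates; the amides, the cinnamoyl double bond and the trans ring should survive, and dilute, cold conditions let isobutene escape before it can alkylate ring B.

## Compound list

1 | 6-bromochromone (6-bromo-4H-chromen-4-one) | O=c1ccoc2ccc(Br)cc12 | starting material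
2 | (4-hydroxyphenyl)boronic acid | OB(O)c1ccc(O)cc1 | starting material
3 | (2R)-6-bromo-2-(4-hydroxyphenyl)chroman-4-one | O=C1C[C@H](c2ccc(O)cc2)Oc2ccc(Br)cc12 | intermediate
4 | 4-[(2R)-6-bromo-4-oxochroman-2-yl]phenyl pivalate | O=C1C[C@H](c2ccc(OC(=O)C(C)(C)C)cc2)Oc2ccc(Br)cc12 | intermediate
5 | 4-[(2R)-6-bromo-4-methoxy-2H-chromen-2-yl]phenyl pivalate (methyl enol ether, not isolated) | COC1=C[C@H](c2ccc(OC(=O)C(C)(C)C)cc2)Oc2ccc(Br)cc12 | intermediate
6 | 4-[(2S,3S)-3-[acetoxy(phenyl)-λ3-iodanyl]-6-bromo-4,4-dimethoxychroman-2-yl]phenyl pivalate (iodine trans to the aryl group, not isolated) | COC1(OC)[C@@H](I(OC(C)=O)c2ccccc2)[C@H](c2ccc(OC(=O)C(C)(C)C)cc2)Oc2ccc(Br)cc12 | intermediate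
7 | 4-[(2R,3R)-5-bromo-3-(trimethoxymethyl)-2,3-dihydrobenzofuran-2-yl]phenyl pivalate (orthoester, not isolated) | Brc1ccc2c(c1)[C@@H](C(OC)(OC)OC)[C@H](c1ccc(OC(=O)C(C)(C)C)cc1)O2 | intermediate
8 | methyl (2R,3R)-5-bromo-2-[4-(pivaloyloxy)phenyl]-2,3-dihydrobenzofuran-3-carboxylate | Brc1ccc2c(c1)[C@@H](C(=O)OC)[C@H](c1ccc(OC(=O)C(C)(C)C)cc1)O2 | intermediate
9 | acrylic acid | C=CC(=O)O | starting material
10 | (E)-3-[(2R,3R)-3-(methoxycarbonyl)-2-[4-(pivaloyloxy)phenyl]-2,3-dihydrobenzofuran-5-yl]acrylic acid | OC(=O)/C=C/c1ccc2c(c1)[C@@H](C(=O)OC)[C@H](c1ccc(OC(=O)C(C)(C)C)cc1)O2 | intermediate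
11 | (2R,3R)-5-[(E)-2-carboxyvinyl]-2-(4-hydroxyphenyl)-2,3-dihydrobenzofuran-3-carboxylic acid | OC(=O)/C=C/c1ccc2c(c1)[C@@H](C(=O)O)[C@H](c1ccc(O)cc1)O2 | intermediate
12 | N,N'-di-Boc-agmatine [N-(4-aminobutyl)-N',N''-bis(tert-butoxycarbonyl)guanidine] | NCCCCN=C(NC(=O)OC(C)(C)C)NC(=O)OC(C)(C)C | starting material
13 | (2R,3R)-N-{4-[N',N''-bis(tert-butoxycarbonyl)guanidino]butyl}-5-[(E)-3-({4-[N',N''-bis(tert-butoxycarbonyl)guanidino]butyl}amino)-3-oxoprop-1-en-1-yl]-2-(4-hydroxyphenyl)-2,3-dihydrobenzofuran-3-carboxamide | CC(C)(C)OC(=O)NC(NC(=O)OC(C)(C)C)=NCCCCNC(=O)/C=C/c1ccc2c(c1)[C@@H](C(=O)NCCCCN=C(NC(=O)OC(C)(C)C)NC(=O)OC(C)(C)C)[C@H](c1ccc(O)cc1)O2 | intermediate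
14 | (2R,3R)-N-(4-guanidinobutyl)-5-[(E)-3-[(4-guanidinobutyl)amino]-3-oxoprop-1-en-1-yl]-2-(4-hydroxyphenyl)-2,3-dihydrobenzofuran-3-carboxamide | NC(N)=NCCCCNC(=O)/C=C/c1ccc2c(c1)[C@@H](C(=O)NCCCCN=C(N)N)[C@H](c1ccc(O)cc1)O2 | target

## Step count and risks

Total step count: 7. Longest linear sequence: 7 steps (1 → 14).

**Step 3 (key step).** The most likely failure is migration of ring B in place of ring A, or dehydrogenation to the flavone, if the iodanyl intermediate reacts from its diaxial conformer or ionises before ring A can shift. Acid-promoted loss of the pivalate would add oxidation of the freed phenol by the iodane. Partial syn iodination would give some cis ester, which the base of step 4 should converge to trans.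

The fallback keeps the same 1,2-shift but drives it with a carbene instead of an iodane. It sets out from 4 and returns at 8:
- Ketone 4 is enolised with LiN(SiMe3)2 in THF at −78 °C and trapped at once with CF3CO2CH2CF3 to give 4-[(2R)-6-bromo-4-oxo-3-(trifluoroacetyl)chroman-2-yl]phenyl pivalate F1.
- Detrifluoroacetylative diazo transfer (CH3SO2N3, Et3N, H2O, MeCN, rt) gives 4-[(2S)-6-bromo-3-diazo-4-oxochroman-2-yl]phenyl pivalate F2. The spatial arrangement at C2 is that of 4; the descriptor changes because the diazo carbon outranks the aryl group.
- Photolysis of F2 in methanol (Wolff rearrangement) moves C4a to C3 and should give the ring-contracted ester, partly as the cis isomer methyl (2R,3S)-5-bromo-2-[4-(pivaloyloxy)phenyl]-2,3-dihydrobenzofuran-3-carboxylate F3.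
- DBU in CH2Cl2 equilibrates F3 to 8.

**Step 1.** Protodeboronation of the electron-rich boronic acid and binding of the phenol to the cationic palladium may starve the catalytic cycle or erode facial selectivity. The 4'-hydroxyflavanone 3 can also lose optical purity by reversible ring opening if it meets base.

The fallback protects before coupling. It sets out from 2 and returns at 4: acylation of 2 (t-BuCOCl, pyridine, then aqueous work-up) gives [4-(pivaloyloxy)phenyl]boronic acid F4, whose conjugate addition to 1 under the catalyst of step 1 gives 4 directly, so the free-phenol flavanone never exists.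

**Step 5.** Once the phenoxide is free, expulsion of O1 from C2 to a quinone methide followed by loss of the C3 proton would open the ring irreversibly to an achiral stilbene acid. The hindered C3 ester may also hydrolyse slowly and prolong the exposure.

The fallback avoids hydroxide. It sets out from 10 and returns at 13:
- Me3SnOH in ClCH2CH2Cl at 80 °C cleaves only the methyl ester and gives (2R,3R)-5-[(E)-2-carboxyvinyl]-2-[4-(pivaloyloxy)phenyl]-2,3-dihydrobenzofuran-3-carboxylic acid F5. Should the pivalate be lost as well, the product is 11 itself.
- Double amidation of F5 with 12 under the conditions of step 6 gives (2R,3R)-N-{4-[N',N''-bis(tert-butoxycarbonyl)guanidino]butyl}-5-[(E)-3-({4-[N',N''-bis(tert-butoxycarbonyl)guanidino]butyl}amino)-3-oxoprop-1-en-1-yl]-2-[4-(pivaloyloxy)phenyl]-2,3-dihydrobenzofuran-3-carboxamide F6.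
- Hydrazinolysis of the aryl pivalate (N2H4·H2O, THF/MeOH, rt) gives 13.

**Step 6.** Activating two carboxyl groups beside a free phenol may lead to ester formation between molecules, and the hindered, enolisable C3 carboxyl may couple sluggishly, leaving mono-amide.

The fallback forms the two amides separately. It sets out from 8 and 12 and returns at 13:
- 12 is acylated with acryloyl chloride (Et3N, CH2Cl2, −20 °C) to N-{4-[N',N''-bis(tert-butoxycarbonyl)guanidino]butyl}acrylamide F7.
- Heck reaction of 8 with F7 under the conditions of step 4 gives methyl (2R,3R)-5-[(E)-3-({4-[N',N''-bis(tert-butoxycarbonyl)guanidino]butyl}amino)-3-oxoprop-1-en-1-yl]-2-[4-(pivaloyloxy)phenyl]-2,3-dihydrobenzofuran-3-carboxylate F8.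
- LiOH as in step 5 gives (2R,3R)-5-[(E)-3-({4-[N',N''-bis(tert-butoxycarbonyl)guanidino]butyl}amino)-3-oxoprop-1-en-1-yl]-2-(4-hydroxyphenyl)-2,3-dihydrobenzofuran-3-carboxylic acid F9.
- A single coupling of F9 with 12, with activation aimed at the C3 carboxyl alone, gives 13.

## Further compounds

F1 | step 3 | 4-[(2R)-6-bromo-4-oxo-3-(trifluoroacetyl)chroman-2-yl]phenyl pivalate (C3 enolisable, not defined) | O=C1C(C(=O)C(F)(F)F)[C@H](c2ccc(OC(=O)C(C)(C)C)cc2)Oc2ccc(Br)cc12
F2 | step 3 | 4-[(2S)-6-bromo-3-diazo-4-oxochroman-2-yl]phenyl pivalate | O=C1C(=[N+]=[N-])[C@H](c2ccc(OC(=O)C(C)(C)C)cc2)Oc2ccc(Br)cc12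
F3 | step 3 | methyl (2R,3S)-5-bromo-2-[4-(pivaloyloxy)phenyl]-2,3-dihydrobenzofuran-3-carboxylate (cis) | Brc1ccc2c(c1)[C@H](C(=O)OC)[C@H](c1ccc(OC(=O)C(C)(C)C)cc1)O2
F4 | step 1 | [4-(pivaloyloxy)phenyl]boronic acid | CC(C)(C)C(=O)Oc1ccc(B(O)O)cc1
F5 | step 5 | (2R,3R)-5-[(E)-2-carboxyvinyl]-2-[4-(pivaloyloxy)phenyl]-2,3-dihydrobenzofuran-3-carboxylic acid | OC(=O)/C=C/c1ccc2c(c1)[C@@H](C(=O)O)[C@H](c1ccc(OC(=O)C(C)(C)C)cc1)O2
F6 | step 5 | (2R,3R)-N-{4-[N',N''-bis(tert-butoxycarbonyl)guanidino]butyl}-5-[(E)-3-({4-[N',N''-bis(tert-butoxycarbonyl)guanidino]butyl}amino)-3-oxoprop-1-en-1-yl]-2-[4-(pivaloyloxy)phenyl]-2,3-dihydrobenzofuran-3-carboxamide | CC(C)(C)OC(=O)NC(NC(=O)OC(C)(C)C)=NCCCCNC(=O)/C=C/c1ccc2c(c1)[C@@H](C(=O)NCCCCN=C(NC(=O)OC(C)(C)C)NC(=O)OC(C)(C)C)[C@H](c1ccc(OC(=O)C(C)(C)C)cc1)O2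
F7 | step 6 | N-{4-[N',N''-bis(tert-butoxycarbonyl)guanidino]butyl}acrylamide | C=CC(=O)NCCCCN=C(NC(=O)OC(C)(C)C)NC(=O)OC(C)(C)C
F8 | step 6 | methyl (2R,3R)-5-[(E)-3-({4-[N',N''-bis(tert-butoxycarbonyl)guanidino]butyl}amino)-3-oxoprop-1-en-1-yl]-2-[4-(pivaloyloxy)phenyl]-2,3-dihydrobenzofuran-3-carboxylate | CC(C)(C)OC(=O)NC(NC(=O)OC(C)(C)C)=NCCCCNC(=O)/C=C/c1ccc2c(c1)[C@@H](C(=O)OC)[C@H](c1ccc(OC(=O)C(C)(C)C)cc1)O2
F9 | step 6 | (2R,3R)-5-[(E)-3-({4-[N',N''-bis(tert-butoxycarbonyl)guanidino]butyl}amino)-3-oxoprop-1-en-1-yl]-2-(4-hydroxyphenyl)-2,3-dihydrobenzofuran-3-carboxylic acid | CC(C)(C)OC(=O)NC(NC(=O)OC(C)(C)C)=NCCCCNC(=O)/C=C/c1ccc2c(c1)[C@@H](C(=O)O)[C@H](c1ccc(O)cc1)O2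
A1 | alternative 1 | (2R,3S)-2-(4-tert-butoxyphenyl)-3-[(tert-butyldimethylsilyloxy)methyl]-2,3-dihydrobenzofuran (trans) | c1ccc2c(c1)[C@@H](CO[Si](C)(C)C(C)(C)C)[C@H](c1ccc(OC(C)(C)C)cc1)O2
A2 | alternative 1 | tert-butyl{[(2S,3R)-3-(4-tert-butoxyphenyl)-2-ethynyl-3-(ethynyloxy)propyl]oxy}dimethylsilane | C#C[C@@H](CO[Si](C)(C)C(C)(C)C)[C@H](c1ccc(OC(C)(C)C)cc1)OC#C
A3 | alternative 1 | acetylene | C#C
A4 | alternative 2 | (2R,3S)-2-(4-tert-butoxyphenyl)-3-vinyl-2,3-dihydrobenzofuran-5-carbonitrile (cis) | N#Cc1ccc2c(c1)[C@H](C=C)[C@H](c1ccc(OC(C)(C)C)cc1)O2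
A5 | alternative 2 | 3-[(1R,2S)-1-(4-tert-butoxyphenyl)-1-hydroxybut-3-en-2-yl]-4-fluorobenzonitrile | N#Cc1ccc(F)c(c1)[C@H](C=C)[C@H](c1ccc(OC(C)(C)C)cc1)O
A6 | alternative 3 | tert-butyl (2R,3R)-5-bromo-2-(4-hydroxyphenyl)-2,3-dihydrobenzofuran-3-carboxylate | Brc1ccc2c(c1)[C@@H](C(=O)OC(C)(C)C)[C@H](c1ccc(O)cc1)O2
A7 | alternative 3 | tert-butyl 2-(5-bromo-2-hydroxyphenyl)-3-hydroxy-3-(4-hydroxyphenyl)propanoate (mixture of the four stereoisomers) | CC(C)(C)OC(=O)C(c1cc(Br)ccc1O)C(O)c1ccc(O)cc1
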